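Ring A, the benzoate ring, is built rather than bought. Its C3–H/C4–CH3 edge is the disconnection: an acryloyl group on C1 (supplying C2=O and C3–H) and a methallyl group on the aryloxy-bearing C6 (supplying C5 and C4–CH3) are joined by ring-closing olefin metathesis. That one operation forms C3=C4, expels ethylene and gives a cyclohexadienone that enolises at once to the C2 phenol of a methyl salicylate. The substrate is an acyclic push–pull triene, methyl 2-acryloyl-3-aryloxy-5-methylhexa-2,5-dienoate, in which ring B already sits on the ether oxygen with its benzylic alcohol silylated. O-Prenylation and desilylation follow.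

Key step: step 9

Remark 1: the target has no stereocentre and no hindered axis, so "single enantiomer" calls for no asymmetric step.
Remark 2: Ar = 2-{[(tert-butyldimethylsilyl)oxy]methyl}-4,6-dimethoxyphenyl throughout.
Remark 3: the benzylic carbon of ring B is ortho to the ether oxygen and meta to both methoxy groups, so it cannot be the formyl carbon of 2,4-dimethoxybenzaldehyde; that carbon is excised in step 1 and a new one-carbon unit is placed ortho to the phenol in step 2.
Remark 4: C–C bond formation at C2 of an ester trienolate leaves the alkene at C3=C4, so step 8 must also return it to C2=C3; the skipped methallyl arm is kept away from strong base after that point.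

Step 1
Reactants: 1 2,4-dimethoxybenzaldehyde
Product: 3 2,4-dimethoxyphenol, via 2,4-dimethoxyphenyl formate 2 (not isolated)
Conditions: mCPBA, CH2Cl2, 0 °C to rt; aq. NaHCO3 wash; then K2CO3 (cat.), MeOH, rt
Reagents that add atoms: 3-chloroperoxybenzoic acid (mCPBA), OOC(=O)c1cccc(Cl)c1
Why: Baeyer–Villiger (Dakin-type) oxidation, in which the electron-rich aryl group migrates to oxygen and the aryl formate is cleaved by mild methanolysis, leaving the phenol oxygen where ring B needs its ether oxygen.

Step 2
Reactants: 3 2,4-dimethoxyphenol; 4 paraformaldehyde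
Product: 5 2-hydroxy-3,5-dimethoxybenzaldehyde
Conditions: MgCl2, Et3N, (CH2O)n, MeCN, reflux
Reagents that add atoms: none
Why: Magnesium-mediated ortho-formylation (Casnati–Skattebøl), in which the magnesium phenoxide delivers formaldehyde to C6, the only free ortho position, and a second equivalent of formaldehyde oxidises the benzylic alkoxide to the aldehyde.

Step 3
Reactants: 5 2-hydroxy-3,5-dimethoxybenzaldehyde
Product: 6 2-(hydroxymethyl)-4,6-dimethoxyphenol
Conditions: NaBH4, MeOH, 0 °C
Reagents that add atoms: none
Why: Borohydride reduction of an aryl aldehyde is fast and leaves the aryl ethers untouched.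

Step 4
Reactants: 6 2-(hydroxymethyl)-4,6-dimethoxyphenol
Product: 7 2-{[(tert-butyldimethylsilyl)oxy]methyl}-4,6-dimethoxyphenol (ArOH)
Conditions: TBSCl (1.05 equiv), imidazole, CH2Cl2, 0 °C
Reagents that add atoms: tert-butyldimethylsilyl chloride (TBSCl), CC(C)(C)[Si](C)(C)Cl
Why: Selective silylation, since the primary benzylic hydroxyl reacts far faster than the hydrogen-bonded phenol flanked by two ortho substituents, and the silyl ether keeps the alcohol from adding to the enol ether later.

Step 5
Reactants: 8 methyl propiolate; 9 3-bromo-2-methylpropene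
Product: 10 methyl 5-methylhex-5-en-2-ynoate
Conditions: CuI (cat.), K2CO3, Bu4NI (cat.), DMF, rt
Reagents that add atoms: none
Why: Copper-catalysed coupling of a terminal alkyne with an allylic halide, in which the copper acetylide of the propiolate is alkylated by the methallyl bromide and SN2 and SN2′ attack give the same product.

Step 6
Reactants: 7 ArOH; 10 methyl 5-methylhex-5-en-2-ynoate
Product: 11 methyl (2E)-3-(ArO)-5-methylhexa-2,5-dienoate
Conditions: K2CO3 (0.3 equiv), DMF, 60 °C
Reagents that add atoms: none
Why: Base-catalysed oxa-Michael addition of the phenoxide to C3 of the ynoate should give the β-aryloxy enoate with the (E)-isomer thermodynamically preferred; any double-bond isomer formed through a transient allenoate is deprotonated to the same trienolate in step 7.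

Step 7
Reactants: 11 methyl (2E)-3-(ArO)-5-methylhexa-2,5-dienoate; 12 acrolein
Product: 14 methyl 3-(ArO)-2-(1-hydroxyprop-2-en-1-yl)-5-methylhexa-3,5-dienoate (diastereomer mixture; racemic), via lithium trienolate 13 (not isolated)
Conditions: LDA, THF, −78 °C; then 12, −78 °C; AcOH quench at −78 °C
Reagents that add atoms: none
Why: Kinetic aldol addition, in which LDA removes a C4 proton and the lithium trienolate attacks the aldehyde carbonyl through its α-carbon (C2) in a lithium-chelated six-membered transition state, with a cold quench to prevent reversal; the two new stereocentres (C2 and the carbinol carbon) form without control and are both erased in step 8.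

Step 8
Reactants: 14 methyl 3-(ArO)-2-(1-hydroxyprop-2-en-1-yl)-5-methylhexa-3,5-dienoate
Product: 16 methyl 2-acryloyl-3-(ArO)-5-methylhexa-2,5-dienoate (drawn as the 2Z isomer; the alkene isomers interconvert), via non-conjugated keto ester 15 (not isolated)
Conditions: Dess–Martin periodinane, NaHCO3, CH2Cl2, 0 °C; then Et3N (cat.), CH2Cl2, 0 °C, short contact
Reagents that add atoms: none
Why: Dess–Martin oxidation converts the allylic carbinol into the vinyl ketone, and the acidic C2–H of the resulting 1,3-dicarbonyl compound is then relayed to C4 by catalytic weak base (the pentadienyl-type anion is reprotonated at its central carbon), so the alkene returns to C2=C3 in push–pull conjugation while the methallyl alkene stays terminal.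

Step 9
Reactants: 16 methyl 2-acryloyl-3-(ArO)-5-methylhexa-2,5-dienoate
Product: 18 methyl 2-(ArO)-6-hydroxy-4-methylbenzoate, via cyclohexadienone 17 (not isolated)
Conditions: Hoveyda–Grubbs II (5 mol %), toluene (0.01 M), 60 °C, acid-free
Reagents that add atoms: none
Why: The ruthenium alkylidene loads onto one terminal alkene, undergoes intramolecular [2+2] cycloaddition with the other to a ruthenacyclobutane and cycloreverts with loss of ethylene, so the acryloyl α-carbon and the methyl-bearing methallyl carbon become the C3=C4 bond (ring-closing metathesis; closest known type: metathesis of 1,4,7-trien-3-ones followed by tautomerisation to phenols). Ring A is closed as a six-membered carbocycle across the two cis substituents of the C2=C3 alkene, and dienone 17 enolises irreversibly to the aromatic, hydrogen-bonded salicylate, which pulls the metathesis forward. No stereocentre is formed. Only the two terminal alkenes can engage the catalyst, because the third alkene is tetrasubstituted and electron-poor, and the only ring they can form is six-membered; the prenyl alkene is introduced afterwards for the same reason. The geometry with acryloyl cis to the methallyl arm is replenished by rotation about the strongly polarised C2=C3 bond, so both alkene isomers should be funnelled to product. Conditions are kept neutral so that the polarised divinyl ketone does not undergo Nazarov cyclisation.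

Step 10
Reactants: 18 methyl 2-(ArO)-6-hydroxy-4-methylbenzoate; 19 1-bromo-3-methylbut-2-ene (prenyl bromide)
Product: 20 methyl 2-(ArO)-4-methyl-6-[(3-methylbut-2-en-1-yl)oxy]benzoate
Conditions: K2CO3, acetone, 55 °C
Reagents that add atoms: none
Why: Williamson etherification, in which the salicylate phenoxide, freed from its hydrogen bond by carbonate in warm acetone, displaces bromide from the primary allylic carbon (SN2).

Step 11
Reactants: 20 methyl 2-(ArO)-4-methyl-6-[(3-methylbut-2-en-1-yl)oxy]benzoate
Product: 21 methyl 2-[2-(hydroxymethyl)-4,6-dimethoxyphenoxy]-4-methyl-6-[(3-methylbut-2-en-1-yl)oxy]benzoate (target)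
Conditions: TBAF, AcOH, THF, 0 °C to rt
Reagents that add atoms: none
Why: Fluoride cleaves the silicon–oxygen bond (desilylation), and acetic acid buffering keeps the liberated alkoxide from attacking the methyl ester.

Compound list
1 | 2,4-dimethoxybenzaldehyde | COc1ccc(C=O)c(OC)c1 | starting material
2 | 2,4-dimethoxyphenyl formate | COc1ccc(OC=O)c(OC)c1 | intermediate (not isolated)
3 | 2,4-dimethoxyphenol | COc1ccc(O)c(OC)c1 | intermediate
4 | paraformaldehyde (written as formaldehyde) | C=O | starting material
5 | 2-hydroxy-3,5-dimethoxybenzaldehyde | COc1cc(C=O)c(O)c(OC)c1 | intermediate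
6 | 2-(hydroxymethyl)-4,6-dimethoxyphenol | COc1cc(CO)c(O)c(OC)c1 | intermediate
7 | 2-{[(tert-butyldimethylsilyl)oxy]methyl}-4,6-dimethoxyphenol | COc1cc(CO[Si](C)(C)C(C)(C)C)c(O)c(OC)c1 | intermediate
8 | methyl propiolate | C#CC(=O)OC | starting material
9 | 3-bromo-2-methylpropene | C=C(C)CBr | starting material
10 | methyl 5-methylhex-5-en-2-ynoate | C=C(C)CC#CC(=O)OC | intermediate
11 | methyl (2E)-3-(ArO)-5-methylhexa-2,5-dienoate | COC(=O)/C=C(/Oc1c(CO[Si](C)(C)C(C)(C)C)cc(OC)cc1OC)CC(C)=C | intermediate
12 | acrolein | C=CC=O | starting material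
13 | lithium trienolate of 11 | [Li+].[O-]C(OC)=CC(Oc1c(CO[Si](C)(C)C(C)(C)C)cc(OC)cc1OC)=CC(C)=C | intermediate (not isolated)
14 | methyl 3-(ArO)-2-(1-hydroxyprop-2-en-1-yl)-5-methylhexa-3,5-dienoate, diastereomer mixture, racemic | COC(=O)C(C(O)C=C)C(Oc1c(CO[Si](C)(C)C(C)(C)C)cc(OC)cc1OC)=CC(C)=C | intermediate
15 | methyl 2-acryloyl-3-(ArO)-5-methylhexa-3,5-dienoate | COC(=O)C(C(=O)C=C)C(Oc1c(CO[Si](C)(C)C(C)(C)C)cc(OC)cc1OC)=CC(C)=C | intermediate (not isolated)
16 | methyl (2Z)-2-acryloyl-3-(ArO)-5-methylhexa-2,5-dienoate | C=CC(=O)/C(C(=O)OC)=C(\CC(C)=C)Oc1c(CO[Si](C)(C)C(C)(C)C)cc(OC)cc1OC | intermediate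
17 | methyl 2-(ArO)-4-methyl-6-oxocyclohexa-1,4-diene-1-carboxylate | COC(=O)C1=C(Oc2c(CO[Si](C)(C)C(C)(C)C)cc(OC)cc2OC)CC(C)=CC1=O | intermediate (not isolated)
18 | methyl 2-(ArO)-6-hydroxy-4-methylbenzoate | COC(=O)c1c(O)cc(C)cc1Oc1c(CO[Si](C)(C)C(C)(C)C)cc(OC)cc1OC | intermediate
19 | 1-bromo-3-methylbut-2-ene | CC(C)=CCBr | starting material
20 | methyl 2-(ArO)-4-methyl-6-[(3-methylbut-2-en-1-yl)oxy]benzoate | COC(=O)c1c(OCC=C(C)C)cc(C)cc1Oc1c(CO[Si](C)(C)C(C)(C)C)cc(OC)cc1OC | intermediate
21 | methyl 2-[2-(hydroxymethyl)-4,6-dimethoxyphenoxy]-4-methyl-6-[(3-methylbut-2-en-1-yl)oxy]benzoate | COC(=O)c1c(OCC=C(C)C)cc(C)cc1Oc1c(CO)cc(OC)cc1OC | target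

Total step count: 11
Longest linear sequence: 10 steps (steps 1–4 and 6–11, from 2,4-dimethoxybenzaldehyde)

Steps most likely to fail

Step 7. The trienolate is ambident, so bond formation may stray from C2 to C4 or C6, and the aldolate may revert on warming and drift to the γ-adduct. Fallback, from 11 back to 16: the bond is made at a carbon fixed by a carbon–iodine bond. Compound 11 is iodinated at C2 (N-iodosuccinimide, AcOH, CH2Cl2, then Et3N) to give methyl 3-(ArO)-2-iodo-5-methylhexa-2,5-dienoate F1. F1 is coupled with acrolein 12 under Nozaki–Hiyama–Kishi conditions (CrCl2, cat. NiCl2, DMF) to give the conjugated carbinol methyl 3-(ArO)-2-(1-hydroxyprop-2-en-1-yl)-5-methylhexa-2,5-dienoate F2. Dess–Martin oxidation of F2 gives 16 directly, with no alkene migration needed.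

Step 9. The acryloyl alkene is electron-poor and the methallyl alkene is 1,1-disubstituted, so ring closure may be outrun by catalyst decay or by intermolecular metathesis. Fallback, from 19 to the target 21: ring A is taken from the pool and the diaryl ether is made by copper catalysis. Prenyl bromide 19 monoalkylates purchased methyl 2,6-dihydroxy-4-methylbenzoate F3 (K2CO3, acetone) to give methyl 2-hydroxy-4-methyl-6-[(3-methylbut-2-en-1-yl)oxy]benzoate F4. Ullmann coupling of F4 with purchased 2-bromo-3,5-dimethoxybenzaldehyde F5 (CuI, N,N-dimethylglycine, Cs2CO3, dioxane, 100 °C) gives methyl 2-(2-formyl-4,6-dimethoxyphenoxy)-4-methyl-6-[(3-methylbut-2-en-1-yl)oxy]benzoate F6. NaBH4 in MeOH at 0 °C reduces the aldehyde to give 21.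

Step 8. The prototropic shift may overshoot, moving the alkene on into conjugation with the former methallyl unit so that this arm loses its terminal alkene; the vinyl ketone may also suffer conjugate addition or oligomerisation under amine. Fallback, from 14 back to 18: the shift is omitted. Compound 14 is oxidised without amine (Dess–Martin periodinane, NaHCO3) and the non-conjugated keto ester 15 is isolated and given directly to the ruthenium catalyst. Its acryloyl and terminal diene alkenes close the same C3=C4 bond to give methyl 2-(ArO)-4-methyl-6-oxocyclohexa-2,4-diene-1-carboxylate F7, which enolises to 18.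

Further compounds
F1 | step 7 | methyl 3-(ArO)-2-iodo-5-methylhexa-2,5-dienoate | COC(=O)C(I)=C(CC(C)=C)Oc1c(CO[Si](C)(C)C(C)(C)C)cc(OC)cc1OC
F2 | step 7 | methyl 3-(ArO)-2-(1-hydroxyprop-2-en-1-yl)-5-methylhexa-2,5-dienoate | COC(=O)C(C(O)C=C)=C(CC(C)=C)Oc1c(CO[Si](C)(C)C(C)(C)C)cc(OC)cc1OC
F3 | step 9 | methyl 2,6-dihydroxy-4-methylbenzoate | COC(=O)c1c(O)cc(C)cc1O
F4 | step 9 | methyl 2-hydroxy-4-methyl-6-[(3-methylbut-2-en-1-yl)oxy]benzoate | COC(=O)c1c(O)cc(C)cc1OCC=C(C)C
F5 | step 9 | 2-bromo-3,5-dimethoxybenzaldehyde | COc1cc(C=O)c(Br)c(OC)c1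
F6 | step 9 | methyl 2-(2-formyl-4,6-dimethoxyphenoxy)-4-methyl-6-[(3-methylbut-2-en-1-yl)oxy]benzoate | COC(=O)c1c(OCC=C(C)C)cc(C)cc1Oc1c(C=O)cc(OC)cc1OC
F7 | step 8 | methyl 2-(ArO)-4-methyl-6-oxocyclohexa-2,4-diene-1-carboxylate | COC(=O)C1C(=O)C=C(C)C=C1Oc1c(CO[Si](C)(C)C(C)(C)C)cc(OC)cc1OC
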